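## Retrosynthetic overview

1. Feature: ring A of the 4'-methoxyflavone (acacetin) half carries oxygen on C5, C7, C8 and C8a and shares the C4a-C8a bond with pyranone ring C. Its C5-C6-C7 stretch equals a ketene carbonyl plus HC≡C-OBn, so the crowded C8-O-C4''' aryl ether can be made while C8 is still an sp3 methine.
2. Last disconnection: two benzyl ethers (7-O of the acacetin half, 5-O of the genkwanin half), removed together by hydrogenolysis.
3. Key disconnection: C5-C6, C7-C8 and C4a-C5, leading back to a 2-aryloxy-2-(4-oxopyran-2-yl)acetyl chloride (ketene precursor) and benzyl ethynyl ether.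
4. The acid chloride comes from a tert-butyl diazo(pyranonyl)acetate by Rh2(OAc)4 O-H insertion into the 4'-OH of 5-O-benzylgenkwanin. The pyranone comes from a 1,3,5-triketone.
5. Ring order: ring C first (triketone cyclodehydration); ring B and the three genkwanin rings are bought; ring A last.

Key step: step 12

Assumption: the target has no stereocentre, so every compound in which the future C8 is sp3 is made and used as a racemate. Locants C2 to C8a without further remark refer to the acacetin half, and ArG stands for 4-[5-(benzyloxy)-7-methoxy-4-oxo-4H-chromen-2-yl]phenyl.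

## Route

Step 1
Reactants: 1 pentane-2,4-dione (acetylacetone); 2 methyl 4-methoxybenzoate
Product: 3 1-(4-methoxyphenyl)hexane-1,3,5-trione
Conditions: NaH (4 equiv), DME, reflux; aq HCl
Reagents that add atoms: none
Why: Claisen-type terminal aroylation of a beta-diketone, in which excess NaH lets the methyl terminus of 1 attack the non-enolisable ester 2 and irreversible deprotonation of the triketone pulls the equilibrium over.

Step 2
Reactants: 3 1-(4-methoxyphenyl)hexane-1,3,5-trione
Product: 4 2-(4-methoxyphenyl)-6-methyl-4H-pyran-4-one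
Conditions: conc. H2SO4, 0 °C; ice
Reagents that add atoms: none
Why: Acid-catalysed cyclodehydration of a 1,3,5-triketone, in which the enol oxygen of one terminal carbonyl adds to the other and loss of water closes ring C, short contact at 0 °C sparing the anisyl ring from sulfonation.

Step 3
Reactants: 4 2-(4-methoxyphenyl)-6-methyl-4H-pyran-4-one
Product: 5 tert-butyl 2-[6-(4-methoxyphenyl)-4-oxo-4H-pyran-2-yl]acetate
Conditions: LiN(SiMe3)2 (2.2 equiv), THF, −78 °C; Boc2O, −78 → −40 °C; AcOH
Reagents that add atoms: di-tert-butyl dicarbonate, CC(C)(C)OC(=O)OC(=O)OC(C)(C)C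
Why: Lateral (vinylogous) lithiation of a 2-methyl-4-pyranone followed by C-acylation, the methyl group being the gamma position of the vinylogous ester and the second equivalent of base storing the more acidic product as its enolate so that a second acylation is held back.

Step 4
Reactants: 5 tert-butyl 2-[6-(4-methoxyphenyl)-4-oxo-4H-pyran-2-yl]acetate
Product: 6 tert-butyl 2-diazo-2-[6-(4-methoxyphenyl)-4-oxo-4H-pyran-2-yl]acetate
Conditions: p-ABSA, DBU, MeCN, 0 °C → rt; stored cold and dark, used promptly
Reagents that add atoms: 4-acetamidobenzenesulfonyl azide (p-ABSA), CC(=O)Nc1ccc(cc1)S(=O)(=O)N=[N+]=[N-]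
Why: Regitz diazo transfer to an activated methylene, the CH2 of 5 being that of a vinylogous beta-keto ester and comparable in acidity with glutaconates, which undergo the same transfer.

Step 5
Reactants: 7 genkwanin (5,4'-dihydroxy-7-methoxyflavone)
Product: 9 4'-O-allyl-5-O-benzylgenkwanin, via 4'-O-allylgenkwanin 8 (not isolated)
Conditions: allyl bromide (1.05 equiv), K2CO3, DMF, rt; then BnBr, 70 °C
Reagents that add atoms: allyl bromide, C=CCBr; benzyl bromide, BrCc1ccccc1
Why: Two Williamson etherifications graded by acidity, the free 4'-OH reacting at room temperature and the 5-OH chelated to C4=O only on heating, and the benzyl group is placed now because after the coupling the acidic methine between ester and pyranone would be C-benzylated under the same conditions.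

Step 6
Reactants: 9 4'-O-allyl-5-O-benzylgenkwanin
Product: 10 5-O-benzylgenkwanin (5-benzyloxy-2-(4-hydroxyphenyl)-7-methoxy-4H-chromen-4-one)
Conditions: Pd(PPh3)4 (5 mol %), morpholine, THF, rt
Reagents that add atoms: none
Why: Tsuji-Trost-type deallylation, in which zerovalent palladium ionises the allyl aryl ether to a pi-allyl complex and the acidic phenoxide while morpholine takes the allyl group, benzyl and methyl ethers being inert.

Step 7
Reactants: 6 tert-butyl 2-diazo-2-[6-(4-methoxyphenyl)-4-oxo-4H-pyran-2-yl]acetate; 10 5-O-benzylgenkwanin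
Product: 11 tert-butyl (±)-2-(ArG-oxy)-2-[6-(4-methoxyphenyl)-4-oxo-4H-pyran-2-yl]acetate
Conditions: Rh2(OAc)4 (2 mol %), ClCH2CH2Cl, 50 °C, slow addition of 6
Reagents that add atoms: none
Why: Rhodium carbenoid O-H insertion into a phenol (oxonium ylide, then proton shift) makes the hindered ether at an sp3 carbon with the only free OH of 10, and the new methine stereocentre (future C8) forms without control as a racemate, which is harmless because it becomes sp2 in step 12.

Step 8
Reactants: 12 benzyl alcohol; 13 trichloroethylene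
Product: 14 benzyl (E)-1,2-dichlorovinyl ether
Conditions: KH, THF, 0 °C; then 13, −50 °C → rt
Reagents that add atoms: none
Why: Elimination-addition of the trichloroethylene route to ynol ethers, in which the alkoxide dehydrochlorinates 13 to dichloroacetylene in the flask and adds to it in anti fashion, which sets the E geometry.

Step 9
Reactants: 14 benzyl (E)-1,2-dichlorovinyl ether
Product: 15 benzyl ethynyl ether
Conditions: n-BuLi (2.3 equiv), Et2O, −78 → −40 °C; H2O, −78 °C; kept below 20 °C and used the same day
Reagents that add atoms: none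
Why: Dehydrochlorination to the chloroalkyne, chlorine-lithium exchange and protonation of the lithium alkoxyacetylide give the terminal ynol ether, and the cold handling respects the [3,3] sigmatropic rearrangement that benzyl alkynyl ethers undergo on mild heating.

Step 10
Reactants: 11 tert-butyl (±)-2-(ArG-oxy)-2-[6-(4-methoxyphenyl)-4-oxo-4H-pyran-2-yl]acetate
Product: 16 (±)-2-(ArG-oxy)-2-[6-(4-methoxyphenyl)-4-oxo-4H-pyran-2-yl]acetic acid
Conditions: TFA, CH2Cl2, 0 °C → rt; toluene co-evaporation below 25 °C
Reagents that add atoms: none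
Why: Acidolysis of a tert-butyl ester (loss of isobutene) avoids the hydroxide that would open the pyranone and flavone rings, keeps the vinylogous beta-keto acid in its protonated form that loses CO2 slowly, and is short and cold enough to leave the aryl benzyl ether in place.

Step 11
Reactants: 16 (±)-2-(ArG-oxy)-2-[6-(4-methoxyphenyl)-4-oxo-4H-pyran-2-yl]acetic acid
Product: 17 (±)-2-(ArG-oxy)-2-[6-(4-methoxyphenyl)-4-oxo-4H-pyran-2-yl]acetyl chloride
Conditions: 1-chloro-N,N,2-trimethylprop-1-en-1-amine (1.1 equiv), CH2Cl2, 0 °C; used as the solution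
Reagents that add atoms: 1-chloro-N,N,2-trimethylprop-1-en-1-amine, CC(C)=C(Cl)N(C)C
Why: Acid chloride formation with an alpha-chloroenamine under neutral conditions, in which the acid adds to the keteniminium form and chloride displaces the amide, so no HCl meets the benzyl ether or the basic pyranone carbonyl groups and the inert amide can stay in the flask.

Step 12
Reactants: 17 (±)-2-(ArG-oxy)-2-[6-(4-methoxyphenyl)-4-oxo-4H-pyran-2-yl]acetyl chloride; 15 benzyl ethynyl ether
Product: 22 8-(ArG-oxy)-7-(benzyloxy)-5-hydroxy-2-(4-methoxyphenyl)-4H-chromen-4-one (dibenzyl ether of the target), via aryloxy(pyranonyl)ketene 18 (not isolated), via 3-benzyloxycyclobutenone 19 (not isolated), via (Z)-dienylketene 20 (not isolated), via 4aH-chromene-4,5-dione tautomer 21 (not isolated)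
Conditions: Et3N (1.2 equiv, slow addition), 15 (1.3 equiv), CH2Cl2, −20 °C → rt; volatiles off below 25 °C, toluene, filter; 110 °C
Reagents that add atoms: none
Why: Proposed new method: Et3N dehydrochlorinates 17 at its doubly activated methine to ketene 18, whose carbonyl carbon (future C5) is attacked by the CH terminus of 15 (future C6) while the oxygen-bearing alkyne carbon (C7) bonds to the ketene alpha carbon (C8), a [2+2] cycloaddition that should give cyclobutenone 19 at or below room temperature, before 15 can rearrange on its own. At 110 °C 19 opens in a conrotatory four-electron electrocyclic reaction that breaks C5-C8, dienylketene 20 closes ring A as a six-membered carbocycle by a disrotatory six-electron electrocyclisation from C5 to C4a (the former C3 of the pyranone), and dione 21, whose C4a-H lies between two carbonyl groups, enolises to the chelated 5-phenol 22. The closest known reaction types are the Danheiser benzannulation of vinylketenes with alkoxy- and siloxyalkynes for the whole cascade and the Moore-Liebeskind ring expansion of 4-alkenyl- and 4-aryl-4-alkoxycyclobutenones for its second half, whereas the C2=C3 bond of a 4-pyranone as vinyl partner and an aryloxyketene drawn from an acid chloride have not been combined in such a cascade. Two selectivities are needed: the orientation of the alkyne, secured by the polarity match of the electron-rich ynol ether terminus with the electrophilic ketene carbonyl carbon (OBn on C7, H on C6), and the sense of ring opening, secured by the donor aryloxy group on C8, which prefers outward rotation and thereby turns the pyranonyl group inward, cis to the ketene arm, while any opening in the other sense is reversible and drains back through 19. No stereocentre survives, since C8 of 19 and C4a of 21 are racemic and both are sp2 in 22. Because O1 and the aryl ether oxygen sit on their carbons before ring A is built, the linkage can only end up at C8 and not at C6.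

Step 13
Reactants: 22 8-(ArG-oxy)-7-(benzyloxy)-5-hydroxy-2-(4-methoxyphenyl)-4H-chromen-4-one
Product: 23 5,7-dihydroxy-8-[4-(5-hydroxy-7-methoxy-4-oxo-4H-chromen-2-yl)phenoxy]-2-(4-methoxyphenyl)-4H-chromen-4-one (target, CNP0124888.0)
Conditions: H2 (1 atm), Pd/C, THF-MeOH, rt
Reagents that add atoms: none
Why: Catalytic hydrogenolysis cleaves both aryl benzyl ethers at once, while the diaryl ether, the two methyl ethers and the flavone C2=C3 bonds are not touched at one atmosphere and room temperature.

## Compound list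

1 | pentane-2,4-dione | CC(=O)CC(C)=O | starting material
2 | methyl 4-methoxybenzoate | COC(=O)c1ccc(OC)cc1 | starting material
3 | 1-(4-methoxyphenyl)hexane-1,3,5-trione | COc1ccc(C(=O)CC(=O)CC(C)=O)cc1 | intermediate
4 | 2-(4-methoxyphenyl)-6-methyl-4H-pyran-4-one | COc1ccc(-c2cc(=O)cc(C)o2)cc1 | intermediate
5 | tert-butyl 2-[6-(4-methoxyphenyl)-4-oxo-4H-pyran-2-yl]acetate | COc1ccc(-c2cc(=O)cc(CC(=O)OC(C)(C)C)o2)cc1 | intermediate
6 | tert-butyl 2-diazo-2-[6-(4-methoxyphenyl)-4-oxo-4H-pyran-2-yl]acetate | COc1ccc(-c2cc(=O)cc(C(=[N+]=[N-])C(=O)OC(C)(C)C)o2)cc1 | intermediate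
7 | genkwanin | COc1cc(O)c2c(=O)cc(-c3ccc(O)cc3)oc2c1 | starting material
8 | 4'-O-allylgenkwanin | COc1cc(O)c2c(=O)cc(-c3ccc(OCC=C)cc3)oc2c1 | intermediate
9 | 4'-O-allyl-5-O-benzylgenkwanin | COc1cc(OCc2ccccc2)c2c(=O)cc(-c3ccc(OCC=C)cc3)oc2c1 | intermediate
10 | 5-O-benzylgenkwanin | COc1cc(OCc2ccccc2)c2c(=O)cc(-c3ccc(O)cc3)oc2c1 | intermediate
11 | tert-butyl (±)-2-(ArG-oxy)-2-[6-(4-methoxyphenyl)-4-oxo-4H-pyran-2-yl]acetate | COc1ccc(-c2cc(=O)cc(C(Oc3ccc(-c4cc(=O)c5c(OCc6ccccc6)cc(OC)cc5o4)cc3)C(=O)OC(C)(C)C)o2)cc1 | intermediate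
12 | benzyl alcohol | OCc1ccccc1 | starting material
13 | trichloroethylene | ClC=C(Cl)Cl | starting material
14 | benzyl (E)-1,2-dichlorovinyl ether | Cl/C=C(/Cl)OCc1ccccc1 | intermediate
15 | benzyl ethynyl ether | C#COCc1ccccc1 | intermediate
16 | (±)-2-(ArG-oxy)-2-[6-(4-methoxyphenyl)-4-oxo-4H-pyran-2-yl]acetic acid | COc1ccc(-c2cc(=O)cc(C(Oc3ccc(-c4cc(=O)c5c(OCc6ccccc6)cc(OC)cc5o4)cc3)C(=O)O)o2)cc1 | intermediate
17 | (±)-2-(ArG-oxy)-2-[6-(4-methoxyphenyl)-4-oxo-4H-pyran-2-yl]acetyl chloride | COc1ccc(-c2cc(=O)cc(C(Oc3ccc(-c4cc(=O)c5c(OCc6ccccc6)cc(OC)cc5o4)cc3)C(=O)Cl)o2)cc1 | intermediate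
18 | 2-(ArG-oxy)-2-[6-(4-methoxyphenyl)-4-oxo-4H-pyran-2-yl]ethenone (ketene) | COc1ccc(-c2cc(=O)cc(C(=C=O)Oc3ccc(-c4cc(=O)c5c(OCc6ccccc6)cc(OC)cc5o4)cc3)o2)cc1 | intermediate
19 | (±)-4-(ArG-oxy)-3-(benzyloxy)-4-[6-(4-methoxyphenyl)-4-oxo-4H-pyran-2-yl]cyclobut-2-en-1-one | COc1ccc(-c2cc(=O)cc(C3(Oc4ccc(-c5cc(=O)c6c(OCc7ccccc7)cc(OC)cc6o5)cc4)C(=O)C=C3OCc3ccccc3)o2)cc1 | intermediate
20 | (Z)-4-(ArG-oxy)-3-(benzyloxy)-4-[6-(4-methoxyphenyl)-4-oxo-4H-pyran-2-yl]buta-1,3-dien-1-one | O=C=C/C(OCc1ccccc1)=C(\c1cc(=O)cc(-c2ccc(OC)cc2)o1)Oc1ccc(-c2cc(=O)c3c(OCc4ccccc4)cc(OC)cc3o2)cc1 | intermediate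
21 | (±)-8-(ArG-oxy)-7-(benzyloxy)-2-(4-methoxyphenyl)-4aH-chromene-4,5-dione | COc1ccc(C2=CC(=O)C3C(=O)C=C(OCc4ccccc4)C(Oc4ccc(-c5cc(=O)c6c(OCc7ccccc7)cc(OC)cc6o5)cc4)=C3O2)cc1 | intermediate
22 | 8-(ArG-oxy)-7-(benzyloxy)-5-hydroxy-2-(4-methoxyphenyl)-4H-chromen-4-one | COc1ccc(-c2cc(=O)c3c(O)cc(OCc4ccccc4)c(Oc4ccc(-c5cc(=O)c6c(OCc7ccccc7)cc(OC)cc6o5)cc4)c3o2)cc1 | intermediate
23 | 5,7-dihydroxy-8-[4-(5-hydroxy-7-methoxy-4-oxo-4H-chromen-2-yl)phenoxy]-2-(4-methoxyphenyl)-4H-chromen-4-one | COc1ccc(-c2cc(=O)c3c(O)cc(O)c(Oc4ccc(-c5cc(=O)c6c(O)cc(OC)cc6o5)cc4)c3o2)cc1 | target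

## Step count and risks

Total step count: 13.
Longest linear sequence: 9 (steps 1, 2, 3, 4, 7, 10, 11, 12, 13).

**Step 12 (the labelled step).**
- The ketene may dimerise, or be intercepted by chloride, amine or traces of water, before it meets the ynol ether.
- The ynol ether may be used up by protonation with the ammonium salt.
- The six-electron closure onto the pyranone double bond may lag behind decomposition of the dienylketene at 110 °C.

The fallback uses known chemistry, sets out from 10 and comes back to the route at 23. Purchased acacetin F1 is dibenzylated (BnBr, K2CO3, DMF, 80 °C) to 5,7-di-O-benzylacacetin F2. It is then iodinated at C8, the position at which fully alkylated 5,7-dioxygenated flavones are attacked (I2, AgO2CCF3, CH2Cl2), to give 8-iodo-5,7-di-O-benzylacacetin F3. An Ullmann diaryl ether coupling of F3 with 10 (CuI, picolinic acid, Cs2CO3, DMSO, 100 °C) gives the tribenzyl ether of the target F4. Hydrogenolysis of F4 under the conditions of step 13 gives 23.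

**Step 10.** The liberated acid is a vinylogous beta-keto acid, so loss of CO2 during acidolysis or concentration is the main danger.

The fallback sets out from 11 and comes back at 17. The decarboxylation is carried through on purpose (TFA, CH2Cl2, then warm toluene) to 2-(ArG-oxymethyl)-6-(4-methoxyphenyl)-4H-pyran-4-one F5. Its OCH2 group is laterally lithiated (LiN(SiMe3)2, THF, −78 °C) and carboxylated with dry CO2. The resulting lithium 2-(ArG-oxy)-2-(pyranonyl)acetate F6 is freed from volatiles and suspended in CH2Cl2. It is converted directly into 17 with (COCl)2 and catalytic DMF at −20 °C, so the free acid never has to be handled.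

**Step 7.** Three processes may outrun the O-H insertion:
- closure of the vinylogous diazo ester to a fused pyrazole;
- carbene dimerisation;
- carbonyl ylide formation with a flavone C=O.

The fallback replaces the carbene by an SN2 displacement, sets out from 5 (with 10 as partner) and comes back at 11. Enolate bromination of 5 (LiN(SiMe3)2, THF, −78 °C; NBS) gives tert-butyl 2-bromo-2-[6-(4-methoxyphenyl)-4-oxo-4H-pyran-2-yl]acetate F7. The phenoxide of 10 displaces the bromide in a Williamson etherification (K2CO3, acetone, rt) to give 11.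

## Further compounds

F1 | step 12 | acacetin (purchased) | COc1ccc(-c2cc(=O)c3c(O)cc(O)cc3o2)cc1
F2 | step 12 | 5,7-di-O-benzylacacetin | COc1ccc(-c2cc(=O)c3c(OCc4ccccc4)cc(OCc4ccccc4)cc3o2)cc1
F3 | step 12 | 8-iodo-5,7-di-O-benzylacacetin | COc1ccc(-c2cc(=O)c3c(OCc4ccccc4)cc(OCc4ccccc4)c(I)c3o2)cc1
F4 | step 12 | tribenzyl ether of the target | COc1ccc(-c2cc(=O)c3c(OCc4ccccc4)cc(OCc4ccccc4)c(Oc4ccc(-c5cc(=O)c6c(OCc7ccccc7)cc(OC)cc6o5)cc4)c3o2)cc1
F5 | step 10 | 2-(ArG-oxymethyl)-6-(4-methoxyphenyl)-4H-pyran-4-one | COc1ccc(-c2cc(=O)cc(COc3ccc(-c4cc(=O)c5c(OCc6ccccc6)cc(OC)cc5o4)cc3)o2)cc1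
F6 | step 10 | lithium (±)-2-(ArG-oxy)-2-[6-(4-methoxyphenyl)-4-oxo-4H-pyran-2-yl]acetate | [Li+].[O-]C(=O)C(Oc1ccc(-c2cc(=O)c3c(OCc4ccccc4)cc(OC)cc3o2)cc1)c1cc(=O)cc(-c2ccc(OC)cc2)o1
F7 | step 7 | tert-butyl (±)-2-bromo-2-[6-(4-methoxyphenyl)-4-oxo-4H-pyran-2-yl]acetate | COc1ccc(-c2cc(=O)cc(C(Br)C(=O)OC(C)(C)C)o2)cc1
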